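**Retrosynthetic overview**
1. Target 20 ← desilylation of 19 ← Mitsunobu angeloylation, with inversion at C6, of macrocyclic alcohol 17.
2. 17 ← closure of the ten-membered ring at C6–C7, the bond made in the 1,10-cyclisation of farnesyl diphosphate: the C7=C11 π-bond of a butenolide allylmetal attacks the C6 aldehyde of 15, setting C6 and C7 and unveiling the 11(13)-methylene.
3. 15 ← anti-selective vinylogous Mukaiyama aldol (C8–C9) between silyloxyfuran 10 (from 3-furanmethanol) and enal 6.
4. 6 ← cross-metathesis with methacrolein (C1=C10) and Brown allylation (C2–C3) of the lactol of tulipalin A (C3–C6, C15).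
5. Ring order: the five-membered lactone is carried from the furan; the ten-membered carbocycle is the only ring formed (step 10).

Assumption: germacrane numbering is used (C8 lactone oxygen, C9 acetate, C6 angelate, C3 hydroxyl, C4=C15 and C11=C13 methylenes, C1=C10 E-olefin), so the target is (3S,6S,7S,8R,9S) = 3β-OH, 6β-OAng, 7α-H, 8β-H, 9α-OAc; the chiral allylborane, Me3SiOOSiMe3 and the bisphosphoramide catalyst are purchased.

**Route**

Step 1
Reactants: 1 α-methylene-γ-butyrolactone (tulipalin A)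
Product: 2 lactol (3-methylideneoxolan-2-ol; ring-chain tautomer of 4-hydroxy-2-methylidenebutanal)
Conditions: i-Bu2AlH (1.05 equiv), CH2Cl2, −78 °C; aq. potassium sodium tartrate
Reagents that add atoms: none
Why: Partial lactone-to-lactol reduction; the aluminium hemiacetal survives at −78 °C until work-up, and 1,2-addition leaves the exocyclic methylene (C4=C15) in place.

Step 2
Reactants: 2 lactol (3-methylideneoxolan-2-ol)
Product: 3 diol (4S)-3-methylidenehept-6-ene-1,4-diol
Conditions: (−)-Ipc2B(allyl) (2.2 equiv; excess covers the free hydroxyl), Et2O, −78 °C to rt; then NaOH, H2O2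
Reagents that add atoms: (−)-B-allyldiisopinocampheylborane, C=CCB([C@@H]1C[C@@H]2C[C@H]([C@H]1C)C2(C)C)[C@@H]1C[C@@H]2C[C@H]([C@H]1C)C2(C)C
Why: Brown asymmetric allylboration of the open hydroxy-aldehyde form; the reagent derived from (+)-α-pinene adds to the Si face through a chair transition state and sets C3 as S.

Step 3
Reactants: 3 diol (4S)-3-methylidenehept-6-ene-1,4-diol
Product: 4 bis-silyl ether (4S)-1,4-bis(tert-butyldimethylsilyloxy)-3-methylidenehept-6-ene
Conditions: TBSCl (2.5 equiv), imidazole, DMF, rt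
Reagents that add atoms: tert-butyldimethylsilyl chloride, CC(C)(C)[Si](C)(C)Cl
Why: Standard silylation of both hydroxyls (Corey conditions); the stereocentre is not touched.

Step 4
Reactants: 4 bis-silyl ether (4S)-1,4-bis(tert-butyldimethylsilyloxy)-3-methylidenehept-6-ene; 5 methacrolein (5 equiv)
Product: 6 enal (2E,5S)-5,8-bis(tert-butyldimethylsilyloxy)-2-methyl-6-methylideneoct-2-enal
Conditions: second-generation Hoveyda–Grubbs catalyst RuCl2(H2IMes)(=CH-C6H4-2-O-i-Pr) (5 mol %), CH2Cl2, 40 °C
Reagents that add atoms: none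
Why: Olefin cross-metathesis of the terminal alkene with methacrolein gives the thermodynamically favoured (E)-2-methyl enal (C1=C10), while the 1,1-disubstituted C4=C15 alkene next to the silyl ether is inert.

Step 5
Reactants: 7 3-furanmethanol
Product: 10 trimethyl({2-[(trimethylsilyl)oxy]furan-3-yl}methoxy)silane, via dilithiated furanmethanol 8 (not isolated), via lithium furylmethoxide 9 (not isolated)
Conditions: n-BuLi (2.2 equiv), THF, −78 to 0 °C; Me3SiOOSiMe3, −78 °C; Me3SiCl, −78 °C to rt; filtration and distillation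
Reagents that add atoms: bis(trimethylsilyl) peroxide, C[Si](C)(C)OO[Si](C)(C)C; chlorotrimethylsilane, C[Si](C)(C)Cl
Why: Alkoxide-directed ortho-lithiation at furan C2, electrophilic oxygenation of the furyllithium with the silyl peroxide, then O-silylation give a 2-silyloxyfuran that already carries C13 at the alcohol oxidation level.

Step 6
Reactants: 6 enal (2E,5S)-5,8-bis(tert-butyldimethylsilyloxy)-2-methyl-6-methylideneoct-2-enal; 10 trimethyl({2-[(trimethylsilyl)oxy]furan-3-yl}methoxy)silane
Product: 12 (5R)-5-[(1S,2E,5S)-5,8-bis(tert-butyldimethylsilyloxy)-1-hydroxy-2-methyl-6-methylideneoct-2-en-1-yl]-3-(hydroxymethyl)furan-2(5H)-one, via C13 trimethylsilyl ether 11 (not isolated)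
Conditions: SiCl4 (1.1 equiv), Denmark (R,R)-binaphthyldiamine bisphosphoramide (5 mol %), i-Pr2NEt (10 mol %), CH2Cl2, −78 °C; aq. NaHCO3/KF; then citric acid, MeOH, 0 °C
Reagents that add atoms: none
Why: Catalytic enantioselective vinylogous Mukaiyama aldol reaction: the furan attacks through C5 on the Re face of the siliconium-bound enal in an open transition state, giving the anti adduct and setting C8 (R) and C9 (S); the expected facial sense of the (R,R)-catalyst is assumed, otherwise its mirror image is used, and mild acid then frees the primary C13 hydroxyl.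

Step 7
Reactants: 12 (5R)-5-[(1S,2E,5S)-5,8-bis(tert-butyldimethylsilyloxy)-1-hydroxy-2-methyl-6-methylideneoct-2-en-1-yl]-3-(hydroxymethyl)furan-2(5H)-one
Product: 13 [(5R)-5-{(1S,2E,5S)-1-acetoxy-5,8-bis(tert-butyldimethylsilyloxy)-2-methyl-6-methylideneoct-2-en-1-yl}-2-oxo-2,5-dihydrofuran-3-yl]methyl acetate
Conditions: Ac2O, pyridine, DMAP (5 mol %), CH2Cl2, 0 °C
Reagents that add atoms: acetic anhydride, CC(=O)OC(C)=O
Why: Acetylation; one reagent installs the C9 acetate of the target and turns the primary allylic alcohol (C13) into the leaving group for the ring closure.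

Step 8
Reactants: 13 diacetate (as above)
Product: 14 [(5R)-5-{(1S,2E,5S)-1-acetoxy-5-(tert-butyldimethylsilyloxy)-8-hydroxy-2-methyl-6-methylideneoct-2-en-1-yl}-2-oxo-2,5-dihydrofuran-3-yl]methyl acetate
Conditions: HF·pyridine, pyridine, THF, 0 °C
Reagents that add atoms: none
Why: Selective cleavage of the primary silyl ether by buffered HF; the hindered secondary allylic TBS ether and both acetates survive.

Step 9
Reactants: 14 primary alcohol (as above)
Product: 15 [(5R)-5-{(1S,2E,5S)-1-acetoxy-5-(tert-butyldimethylsilyloxy)-2-methyl-6-methylidene-8-oxooct-2-en-1-yl}-2-oxo-2,5-dihydrofuran-3-yl]methyl acetate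
Conditions: Dess–Martin periodinane, NaHCO3, CH2Cl2, 0 °C; used crude
Reagents that add atoms: none
Why: Buffered Dess–Martin oxidation gives the β,γ-unsaturated aldehyde (C6) without moving the C4=C15 double bond into conjugation.

Step 10
Reactants: 15 aldehyde (as above)
Product: 17 (3S,6R,7S,8R,9S)-9-acetoxy-3-(tert-butyldimethylsilyloxy)-6-hydroxygermacra-1(10)E,4(15),11(13)-trien-12,8-olide (6α-OH), via allylindium acetate iodide 16 (not isolated)
Conditions: Pd(PPh3)4 (10 mol %), InI (2.5 equiv), THF/DMA 4:1, 25 °C, syringe-pump addition to 2 mM; aq. NH4Cl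
Reagents that add atoms: none
Why: Proposed new method: zerovalent palladium ionises the primary 2-(acyloxymethyl)enoate acetate and InI reduces the π-allyl complex to an allylindium, whose C7=C11 π-bond attacks the C6 aldehyde γ-selectively (the closest known reactions are palladium/InI umpolung carbonyl allylation of allylic acetates and chromium- or zinc/palladium-mediated Barbier closures of ten-membered germacrane rings); C7 is set by attack anti to the C8 substituent (trans ring fusion), C6 by a chair Zimmerman–Traxler transition state with the C5 chain equatorial (E-type cyclic allylmetal gives the anti adduct, 6R), and the in-ring C8–O bond lies in the nodal plane of the allyl system so 1,4-elimination is blocked.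

Step 11
Reactants: 17 macrocyclic 6α-alcohol (as above); 18 angelic acid ((Z)-2-methylbut-2-enoic acid)
Product: 19 (3S,6S,7S,8R,9S)-9-acetoxy-6-angeloyloxy-3-(tert-butyldimethylsilyloxy)germacra-1(10)E,4(15),11(13)-trien-12,8-olide
Conditions: PPh3 and DIAD premixed (3 equiv each), then 18 (3 equiv) and 17, toluene, 0 °C to rt
Reagents that add atoms: none
Why: Mitsunobu esterification; SN2 displacement of the C6 oxyphosphonium by angelate inverts C6 (R to S, 6α to 6β), and because the alcohol rather than the acid is activated the (Z)-angelate is not isomerised to tiglate.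

Step 12
Reactants: 19 silyl ether (as above)
Product: 20 target CNP0115054.1, (3S,6S,7S,8R,9S)-9-acetoxy-6-angeloyloxy-3-hydroxygermacra-1(10)E,4(15),11(13)-trien-12,8-olide
Conditions: HF·pyridine, THF, 0 °C to rt
Reagents that add atoms: none
Why: Acidic fluoride desilylation of the secondary allylic TBS ether; the acetate, the angelate and the α-methylene lactone are stable to these non-basic conditions.

**Compound list**
1 | α-methylene-γ-butyrolactone (tulipalin A) | C=C1CCOC1=O | starting material
2 | 3-methylideneoxolan-2-ol (lactol, anomeric mixture) | OC1OCCC1=C | intermediate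
3 | (4S)-3-methylidenehept-6-ene-1,4-diol | OCCC(=C)[C@@H](O)CC=C | intermediate
4 | (4S)-1,4-bis(tert-butyldimethylsilyloxy)-3-methylidenehept-6-ene | CC(C)(C)[Si](C)(C)OCCC(=C)[C@@H](O[Si](C)(C)C(C)(C)C)CC=C | intermediate
5 | methacrolein | CC(=C)C=O | starting material
6 | (2E,5S)-5,8-bis(tert-butyldimethylsilyloxy)-2-methyl-6-methylideneoct-2-enal | O=C/C(C)=C/C[C@H](O[Si](C)(C)C(C)(C)C)C(=C)CCO[Si](C)(C)C(C)(C)C | intermediate
7 | 3-furanmethanol | OCc1ccoc1 | starting material
8 | 2-lithio-3-(lithiooxymethyl)furan | [Li]OCc1ccoc1[Li] | intermediate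
9 | lithium [2-(trimethylsilyloxy)furan-3-yl]methoxide | [Li]OCc1ccoc1O[Si](C)(C)C | intermediate
10 | trimethyl({2-[(trimethylsilyl)oxy]furan-3-yl}methoxy)silane | C[Si](C)(C)OCc1ccoc1O[Si](C)(C)C | intermediate
11 | (5R)-5-[(1S,2E,5S)-5,8-bis(tert-butyldimethylsilyloxy)-1-hydroxy-2-methyl-6-methylideneoct-2-en-1-yl]-3-[(trimethylsilyloxy)methyl]furan-2(5H)-one | O=C1O[C@@H]([C@@H](O)/C(C)=C/C[C@H](O[Si](C)(C)C(C)(C)C)C(=C)CCO[Si](C)(C)C(C)(C)C)C=C1CO[Si](C)(C)C | intermediate
12 | (5R)-5-[(1S,2E,5S)-5,8-bis(tert-butyldimethylsilyloxy)-1-hydroxy-2-methyl-6-methylideneoct-2-en-1-yl]-3-(hydroxymethyl)furan-2(5H)-one | O=C1O[C@@H]([C@@H](O)/C(C)=C/C[C@H](O[Si](C)(C)C(C)(C)C)C(=C)CCO[Si](C)(C)C(C)(C)C)C=C1CO | intermediate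
13 | [(5R)-5-{(1S,2E,5S)-1-acetoxy-5,8-bis(tert-butyldimethylsilyloxy)-2-methyl-6-methylideneoct-2-en-1-yl}-2-oxo-2,5-dihydrofuran-3-yl]methyl acetate | O=C1O[C@@H]([C@@H](OC(C)=O)/C(C)=C/C[C@H](O[Si](C)(C)C(C)(C)C)C(=C)CCO[Si](C)(C)C(C)(C)C)C=C1COC(C)=O | intermediate
14 | [(5R)-5-{(1S,2E,5S)-1-acetoxy-5-(tert-butyldimethylsilyloxy)-8-hydroxy-2-methyl-6-methylideneoct-2-en-1-yl}-2-oxo-2,5-dihydrofuran-3-yl]methyl acetate | O=C1O[C@@H]([C@@H](OC(C)=O)/C(C)=C/C[C@H](O[Si](C)(C)C(C)(C)C)C(=C)CCO)C=C1COC(C)=O | intermediate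
15 | [(5R)-5-{(1S,2E,5S)-1-acetoxy-5-(tert-butyldimethylsilyloxy)-2-methyl-6-methylidene-8-oxooct-2-en-1-yl}-2-oxo-2,5-dihydrofuran-3-yl]methyl acetate | O=C1O[C@@H]([C@@H](OC(C)=O)/C(C)=C/C[C@H](O[Si](C)(C)C(C)(C)C)C(=C)CC=O)C=C1COC(C)=O | intermediate
16 | allylindium derived from 15 (In(I)(OAc) on C13 in place of the primary acetate) | O=C1O[C@@H]([C@@H](OC(C)=O)/C(C)=C/C[C@H](O[Si](C)(C)C(C)(C)C)C(=C)CC=O)C=C1C[In](I)OC(C)=O | intermediate
17 | (3S,6R,7S,8R,9S)-9-acetoxy-3-(tert-butyldimethylsilyloxy)-6-hydroxygermacra-1(10)E,4(15),11(13)-trien-12,8-olide | C=C1C(=O)O[C@@H]2[C@@H]1[C@H](O)CC(=C)[C@@H](O[Si](C)(C)C(C)(C)C)C/C=C(\C)[C@@H]2OC(C)=O | intermediate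
18 | angelic acid, (Z)-2-methylbut-2-enoic acid | C/C=C(/C)C(=O)O | starting material
19 | (3S,6S,7S,8R,9S)-9-acetoxy-6-angeloyloxy-3-(tert-butyldimethylsilyloxy)germacra-1(10)E,4(15),11(13)-trien-12,8-olide | C=C1C(=O)O[C@@H]2[C@@H]1[C@@H](OC(=O)/C(C)=C\C)CC(=C)[C@@H](O[Si](C)(C)C(C)(C)C)C/C=C(\C)[C@@H]2OC(C)=O | intermediate
20 | CNP0115054.1, (3S,6S,7S,8R,9S)-9-acetoxy-6-angeloyloxy-3-hydroxygermacra-1(10)E,4(15),11(13)-trien-12,8-olide | C=C1C(=O)O[C@@H]2[C@@H]1[C@@H](OC(=O)/C(C)=C\C)CC(=C)[C@@H](O)C/C=C(\C)[C@@H]2OC(C)=O | target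

**Step count**
Total: 12 steps. Longest linear sequence: 11 steps (steps 1–4 and 6–12, from 1).

**Three steps most likely to fail**

Step 10 (ring closure). Risks are oligomerisation, β-hydride loss or ionisation of the C9 acetate at palladium, and a facial outcome at C7 or C6 that differs from the chair prediction. The fallback sets out from 13 and makes the nucleophile isolable. Pd2(dba)3-catalysed borylation of the primary allylic acetate with B2pin2 in DMSO gives the pinacol allylboronate F1. HF·pyridine then frees the primary hydroxyl to give the boronate alcohol F2, and Dess–Martin oxidation gives the boronate aldehyde F3. F3 can be handled because 2-alkoxycarbonyl allylboronates add to aldehydes only slowly without a catalyst. Sc(OTf)3 (10 mol %) in toluene at 2 mM then triggers a closed-transition-state allylboration that needs no reducing metal and comes back to the route at 17 after hydrolytic work-up. If either closure instead delivers the 6β-alcohol F4 (the C6 epimer of 17), F4 is esterified with retention using the mixed anhydride of 18 and 2,4,6-trichlorobenzoyl chloride (Et3N, toluene, 80 °C, no DMAP) and joins the route at 19.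

Step 11 (Mitsunobu inversion at a hindered ring carbinol). Risks are elimination toward C5 or C7 and phosphine addition to the α-methylene lactone. The fallback sets out from 17: ClCH2SO2Cl and pyridine give the chloromethanesulfonate F5. Cesium angelate (from 18 and Cs2CO3) with 18-crown-6 in toluene displaces it with inversion, without phosphine or azodicarboxylate, and comes back to the route at 19.

Step 6 (vinylogous aldol with the C13-oxygenated silyloxyfuran). Risks are ionisation of the furylmethyl silyl ether under SiCl4 and eroded anti or facial selectivity. The fallback sets out from 6 and uses commercial 2-(trimethylsilyloxy)furan, the best-precedented nucleophile for this catalyst, to give the C13-free butenolide F6. C13 is then installed by Morita–Baylis–Hillman hydroxymethylation (aqueous formaldehyde, PMe3 cat., THF), which comes back to the route at 12.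

**Further compounds**
F1 | step 10 | pinacol ester of [(5R)-5-{(1S,2E,5S)-1-acetoxy-5,8-bis(tert-butyldimethylsilyloxy)-2-methyl-6-methylideneoct-2-en-1-yl}-2-oxo-2,5-dihydrofuran-3-yl]methylboronic acid | O=C1O[C@@H]([C@@H](OC(C)=O)/C(C)=C/C[C@H](O[Si](C)(C)C(C)(C)C)C(=C)CCO[Si](C)(C)C(C)(C)C)C=C1CB1OC(C)(C)C(C)(C)O1
F2 | step 10 | 8-hydroxy analogue of F1 (primary silyl ether removed) | O=C1O[C@@H]([C@@H](OC(C)=O)/C(C)=C/C[C@H](O[Si](C)(C)C(C)(C)C)C(=C)CCO)C=C1CB1OC(C)(C)C(C)(C)O1
F3 | step 10 | 8-oxo analogue of F1 (boronate aldehyde) | O=C1O[C@@H]([C@@H](OC(C)=O)/C(C)=C/C[C@H](O[Si](C)(C)C(C)(C)C)C(=C)CC=O)C=C1CB1OC(C)(C)C(C)(C)O1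
F4 | step 10 | (3S,6S,7S,8R,9S)-9-acetoxy-3-(tert-butyldimethylsilyloxy)-6-hydroxygermacra-1(10)E,4(15),11(13)-trien-12,8-olide (6β-alcohol, C6 epimer of 17) | C=C1C(=O)O[C@@H]2[C@@H]1[C@@H](O)CC(=C)[C@@H](O[Si](C)(C)C(C)(C)C)C/C=C(\C)[C@@H]2OC(C)=O
F5 | step 11 | (3S,6R,7R,8R,9S)-9-acetoxy-3-(tert-butyldimethylsilyloxy)-6-[(chloromethanesulfonyl)oxy]germacra-1(10)E,4(15),11(13)-trien-12,8-olide | C=C1C(=O)O[C@@H]2[C@@H]1[C@H](OS(=O)(=O)CCl)CC(=C)[C@@H](O[Si](C)(C)C(C)(C)C)C/C=C(\C)[C@@H]2OC(C)=O
F6 | step 6 | (5R)-5-[(1S,2E,5S)-5,8-bis(tert-butyldimethylsilyloxy)-1-hydroxy-2-methyl-6-methylideneoct-2-en-1-yl]furan-2(5H)-one | O=C1O[C@@H]([C@@H](O)/C(C)=C/C[C@H](O[Si](C)(C)C(C)(C)C)C(=C)CCO[Si](C)(C)C(C)(C)C)C=C1
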